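The cedar run read 58.0% of target at 20.0 s and 59.8% at 30.0 s, with 0.9% of substrate left.

| flask | substrate | first nucleophile | second nucleophile | protic impurity | temperature | remark | time |
|---|---|---|---|---|---|---|---|
| cedar | 0.24 M | 1.2 equiv | 5 equiv | 8 mM | 0 °C | run made earlier |  |
| south-east | 0.16 M | 1.20 equiv | 5.00 equiv | 8.00 mM | 0 °C |  | 2.5 min |
| north | 0.16 M | 1.20 equiv | 5.00 equiv | 8.00 mM | 20 °C |  | 2.5 min |

- cedar (time / s: target / %, substrate / %): 10.0: 47.2, 15.5; 20.0: 58.0, 2.1; 30.0: 59.8, 0.9

(each reading ± 0.3 percentage points)

* the flask with the highest amount of target, in percent of the substrate charged ("all alike" if they lie within 1.5 percentage points) (south-east / north / all alike)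
* final target, as a percentage of the substrate charged, in south-east
* final target, as a percentage of the substrate charged, in north

My bench rule was that two nucleophiles competing for one species at one temperature share it by the ratio of their charges, so equal equivalents at that temperature give equal plateaus. This was an assumption: the readings gave target and substrate, and neither a competing step nor its product. I took the substrate that did not become target to be lost to the second nucleophile. I then defined the selectivity factor as target over the rest of the substrate, divided by equivalents of first nucleophile over equivalents of second nucleophile.

factor = (59.8% / 40.2%) / (1.2 equiv / 5 equiv) = 6.20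

South-east and north have the same equivalents as cedar, so I reckoned the same split for both.

charge ratio = 0.240; target over the rest = 1.49; target = 59.8%

The runs do not show what temperature does, so for north I guessed that both captures warm alike, and I expected the flasks to come out alike.

The rule needs first nucleophile to remain present. I therefore set the target it must make, plus the equivalents of protic impurity it may meet, against its charge, and called this the load.

load = (59.8% + 8.00 mM / 0.16 M) / 1.20 equiv = 0.540

I held the rule while the load stood well under 1, the point where first nucleophile becomes the limiting reagent.

The forecast differed, with south-east on top at 53% against 45% in north, on the guess that “an intermediate partitions between bimolecular capture by second nucleophile and unimolecular loss”.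

The flasks came out all alike, with 59.8% of target in south-east and 59.1% in north.

    second nucleophile + intermediate → other capture product (k = 30.0 M⁻¹ s⁻¹, Ea = 46.0 kJ mol⁻¹)
    second nucleophile → decomposed reagent (k = 1.00 s⁻¹, Ea = 69.0 kJ mol⁻¹)
    substrate ⇌ intermediate (K = 0.130, k = 1.90 s⁻¹, Ea = 75.0 kJ mol⁻¹, ΔH = −35.0 kJ mol⁻¹)
    first nucleophile + protic impurity → quenched reagent (k = 0.840 M⁻¹ s⁻¹, Ea = 47.0 kJ mol⁻¹)
    2 second nucleophile → self-condensation product (k = 0.0560 M⁻¹ s⁻¹, Ea = 41.0 kJ mol⁻¹)
    first nucleophile + intermediate → target (k = 95.0 M⁻¹ s⁻¹, Ea = 41.0 kJ mol⁻¹)
    (constants at 20 °C)

In north at 0.0104 min, first nucleophile took the intermediate 1.2 times as fast as second nucleophile did. North ended with target over other capture product at 1.45, beside the 1.49 from the factor. For the neighbour of north with 0.480 equiv of first nucleophile, the factor gave 37.3% of target, at a load of 0.881. That neighbour ended with 42.8% of target, 57.2% of other capture product and 4.84% of its first nucleophile still there.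

All runs come from a simulation for an exercise, noise included.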